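## Retrosynthetic overview

Numbering: furo[3,4-c]furan-1-one, C1(=O)–O2–C3(guaiacyl)–C3a–C4H2–O5–C6(catechol)–C6a; ring A = γ-lactone, ring B = oxolane.
Target 13 ⇐ 12 (hydrogenolysis of three OBn and of C6a–Br) ⇐ 10 (bromomethoxylation, then ketal reduction: a formal anti addition of H2 across C6=C6a that sets C6 and C6a).
10 ⇐ β-keto ester 8 by one oxidative radical cyclisation/ring-expansion cascade: the C6a–C3a bond closes ring A first, then the O5–C4 bond closes ring B.
Enabling feature: with C6 held at the ketone level, C6a is the central carbon of a 1,3-dicarbonyl (lactone carbonyl C1 and ketone C6), so it can be oxidised to a radical and its enol oxygen becomes O5; the ring A ester link C1–O2–C3 places it three atoms from the C3a=C4 vinyl group (5-exo).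
8 ⇐ (S)-allylic alcohol 4 (C3; from O-benzylvanillin 1, vinyl Grignard, lipase resolution) + aroylketene from acid 5 and Meldrum's acid 6.

Key step: step 4

Remark: catalytic hydrogenation of the C6=C6a bond of 10 would add both hydrogens from the convex face and give the C6 epimer of the target; the two hydrogens are therefore introduced in separate steps on opposite faces, with bromine as a temporary blocking group at C6a.

## Route

Step 1
Reactants: 1 4-(benzyloxy)-3-methoxybenzaldehyde; 2 vinylmagnesium bromide
Product: 3 (±)-1-[4-(benzyloxy)-3-methoxyphenyl]prop-2-en-1-ol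
Conditions: THF, −78 to 0 °C; then aq. NH4Cl
Reagents that add atoms: none
Why: Grignard 1,2-addition of the vinyl nucleophile to the aldehyde should give the allylic alcohol; the new carbinol centre is formed as a racemate and is resolved in step 2.

Step 2
Reactants: 3 (±)-1-[4-(benzyloxy)-3-methoxyphenyl]prop-2-en-1-ol
Product: 4 (S)-1-[4-(benzyloxy)-3-methoxyphenyl]prop-2-en-1-ol
Conditions: Novozym 435 (immobilised Candida antarctica lipase B), vinyl acetate, MTBE, 30 °C, stopped just past half conversion; chromatography on Et3N-deactivated silica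
Reagents that add atoms: none
Why: Lipase-catalysed kinetic resolution (enantioselective transesterification): with aryl as the large and vinyl as the medium substituent the enzyme is expected to acetylate the (R)-alcohol and leave the (S)-alcohol, which carries the future C3 stereocentre.

Step 3
Reactants: 4 (S)-1-[4-(benzyloxy)-3-methoxyphenyl]prop-2-en-1-ol; 5 3,4-bis(benzyloxy)benzoic acid; 6 Meldrum's acid
Product: 8 (1S)-1-[4-(benzyloxy)-3-methoxyphenyl]prop-2-en-1-yl 3-[3,4-bis(benzyloxy)phenyl]-3-oxopropanoate, via acyl Meldrum's acid 7 (not isolated)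
Conditions: 5, 6, DCC, DMAP, CH2Cl2, 0 °C to rt, filtration and cold aq. KHSO4 wash; then 4, toluene, 80 °C
Reagents that add atoms: none
Why: C-Acylation of Meldrum's acid and thermal loss of acetone and CO2 give an aroylketene that is trapped by the hydroxyl group of 4 (acylketene esterification), so the carbinol C–O bond is never broken and the (S) configuration is retained.

Step 4
Reactants: 8 (1S)-1-[4-(benzyloxy)-3-methoxyphenyl]prop-2-en-1-yl 3-[3,4-bis(benzyloxy)phenyl]-3-oxopropanoate
Product: 10 (3S,3aR)-6-[3,4-bis(benzyloxy)phenyl]-3-[4-(benzyloxy)-3-methoxyphenyl]-3a,4-dihydro-1H,3H-furo[3,4-c]furan-1-one, via acylcyclopropane lactone 9 (not isolated)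
Conditions: Mn(OAc)3·2H2O (2.2 equiv), Cu(OAc)2·H2O (0.5 equiv), degassed AcOH, 40 °C; then, same flask, AcOH evaporated, DABCO (3 equiv), DMSO, 100 °C
Reagents that add atoms: none
Why: Mn(OAc)3 (trivalent manganese) oxidises the enol of the 1,3-dicarbonyl unit to an electrophilic α-radical at the future C6a, which adds 5-exo-trig to the internal carbon of the tethered vinyl group (new C6a–C3a bond, ring A closed), and Cu(OAc)2 intercepts the primary C4 radical as an alkylcopper intermediate (formally trivalent copper) that collapses by 3-exo-tet C-alkylation to the acylcyclopropane 9. The closest known reactions are this same oxidative cyclisation of 1-arylallyl β-keto esters to 1-acyl-3-oxabicyclo[3.1.0]hexan-2-ones and the amine-catalysed Cloke–Wilson rearrangement of doubly activated cyclopropyl ketones. DABCO should open 9 by SN2 attack at the unsubstituted cyclopropane CH2 (C4), and the ketone enolate oxygen then displaces the ammonium group in a 5-exo-tet O-alkylation, which forms the O5–C4 bond and closes ring B as the 4,5-dihydrofuran. The only new stereocentre, C3a, is controlled by the C3 carbinol centre of 4: the aryl group sits pseudo-equatorially in the cyclisation transition state, so H-3a ends up trans to H-3. The step needs 5-exo rather than 6-endo addition, secured by the three-atom ester tether and the unsubstituted alkene terminus, and ring opening at C4 rather than C3a, secured by the SN2 preference of DABCO for the CH2 carbon; O-closure is the sink because it gives a strain-free push–pull enol ether conjugated with the lactone and the aryl ring.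

Step 5
Reactants: 10 (3S,3aR)-6-[3,4-bis(benzyloxy)phenyl]-3-[4-(benzyloxy)-3-methoxyphenyl]-3a,4-dihydro-1H,3H-furo[3,4-c]furan-1-one
Product: 11 (3S,3aR,6aR)-6-[3,4-bis(benzyloxy)phenyl]-3-[4-(benzyloxy)-3-methoxyphenyl]-6a-bromo-6-methoxytetrahydro-1H,3H-furo[3,4-c]furan-1-one (both C6 ketal epimers)
Conditions: NBS (1.05 equiv), NaHCO3, MeOH/CH2Cl2, −40 °C, dark
Reagents that add atoms: N-bromosuccinimide, O=C1CCC(=O)N1Br; methanol, CO
Why: Electrophilic bromo-alkoxylation of the cyclic enol ether: Br+ can reach C6a only from the convex face, cis to H-3a, because the bicycle must stay cis-fused, and methanol traps the aryl-stabilised oxocarbenium ion at C6, whose ketal configuration is irrelevant.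

Step 6
Reactants: 11 (3S,3aR,6aR)-6-[3,4-bis(benzyloxy)phenyl]-3-[4-(benzyloxy)-3-methoxyphenyl]-6a-bromo-6-methoxytetrahydro-1H,3H-furo[3,4-c]furan-1-one
Product: 12 (3S,3aR,6R,6aR)-6-[3,4-bis(benzyloxy)phenyl]-3-[4-(benzyloxy)-3-methoxyphenyl]-6a-bromotetrahydro-1H,3H-furo[3,4-c]furan-1-one
Conditions: Et3SiH (3 equiv), Me3SiOTf (0.2 equiv), CH2Cl2, −78 to −40 °C
Reagents that add atoms: none
Why: Silane (ionic) reduction of the aryl ketal through the planar 2-aryl oxocarbenium ion: the exo face of C6 is shielded by the adjacent exo C6a–Br bond (steric and bromonium-type shielding, attack antiperiplanar to C–Br), so hydride should enter from the endo face and leave the aryl group exo, trans to the lactone carbonyl.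

Step 7
Reactants: 12 (3S,3aR,6R,6aR)-6-[3,4-bis(benzyloxy)phenyl]-3-[4-(benzyloxy)-3-methoxyphenyl]-6a-bromotetrahydro-1H,3H-furo[3,4-c]furan-1-one
Product: 13 (3S,3aR,6S,6aS)-6-(3,4-dihydroxyphenyl)-3-(4-hydroxy-3-methoxyphenyl)tetrahydro-1H,3H-furo[3,4-c]furan-1-one
Conditions: H2 (1 atm), 10% Pd/C, NaOAc, EtOAc/MeOH, rt, stopped on complete debenzylation
Reagents that add atoms: none
Why: Catalytic hydrogenolysis cleaves the three benzyl ethers and the tertiary α-bromo lactone C–Br bond; the new H-6a can only be cis to H-3a, since a trans-fused bicycle is prohibitively strained and the lactone α-centre would equilibrate to the cis fusion through its enol.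

## Compound list

1 | 4-(benzyloxy)-3-methoxybenzaldehyde (O-benzylvanillin) | COc1cc(C=O)ccc1OCc1ccccc1 | starting material
2 | vinylmagnesium bromide | C=C[Mg]Br | starting material
3 | (±)-1-[4-(benzyloxy)-3-methoxyphenyl]prop-2-en-1-ol | COc1cc(C(O)C=C)ccc1OCc1ccccc1 | intermediate
4 | (S)-1-[4-(benzyloxy)-3-methoxyphenyl]prop-2-en-1-ol | COc1cc([C@@H](O)C=C)ccc1OCc1ccccc1 | intermediate
5 | 3,4-bis(benzyloxy)benzoic acid | OC(=O)c1ccc(OCc2ccccc2)c(OCc2ccccc2)c1 | starting material
6 | Meldrum's acid (2,2-dimethyl-1,3-dioxane-4,6-dione) | CC1(C)OC(=O)CC(=O)O1 | starting material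
7 | 5-{[3,4-bis(benzyloxy)phenyl](hydroxy)methylidene}-2,2-dimethyl-1,3-dioxane-4,6-dione | CC1(C)OC(=O)C(=C(O)c2ccc(OCc3ccccc3)c(OCc3ccccc3)c2)C(=O)O1 | intermediate
8 | (1S)-1-[4-(benzyloxy)-3-methoxyphenyl]prop-2-en-1-yl 3-[3,4-bis(benzyloxy)phenyl]-3-oxopropanoate | COc1cc([C@@H](OC(=O)CC(=O)c2ccc(OCc3ccccc3)c(OCc3ccccc3)c2)C=C)ccc1OCc1ccccc1 | intermediate
9 | (1R,4S,5S)-1-[3,4-bis(benzyloxy)benzoyl]-4-[4-(benzyloxy)-3-methoxyphenyl]-3-oxabicyclo[3.1.0]hexan-2-one | COc1cc([C@H]2OC(=O)[C@]3(C(=O)c4ccc(OCc5ccccc5)c(OCc5ccccc5)c4)C[C@H]23)ccc1OCc1ccccc1 | intermediate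
10 | (3S,3aR)-6-[3,4-bis(benzyloxy)phenyl]-3-[4-(benzyloxy)-3-methoxyphenyl]-3a,4-dihydro-1H,3H-furo[3,4-c]furan-1-one | COc1cc([C@H]2OC(=O)C3=C(c4ccc(OCc5ccccc5)c(OCc5ccccc5)c4)OC[C@H]23)ccc1OCc1ccccc1 | intermediate
11 | (3S,3aR,6aR)-6-[3,4-bis(benzyloxy)phenyl]-3-[4-(benzyloxy)-3-methoxyphenyl]-6a-bromo-6-methoxytetrahydro-1H,3H-furo[3,4-c]furan-1-one (C6 epimers) | COc1cc([C@H]2OC(=O)[C@@]3(Br)[C@@H]2COC3(OC)c2ccc(OCc3ccccc3)c(OCc3ccccc3)c2)ccc1OCc1ccccc1 | intermediate
12 | (3S,3aR,6R,6aR)-6-[3,4-bis(benzyloxy)phenyl]-3-[4-(benzyloxy)-3-methoxyphenyl]-6a-bromotetrahydro-1H,3H-furo[3,4-c]furan-1-one | COc1cc([C@H]2OC(=O)[C@@]3(Br)[C@@H]2CO[C@@H]3c2ccc(OCc3ccccc3)c(OCc3ccccc3)c2)ccc1OCc1ccccc1 | intermediate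
13 | (3S,3aR,6S,6aS)-6-(3,4-dihydroxyphenyl)-3-(4-hydroxy-3-methoxyphenyl)tetrahydro-1H,3H-furo[3,4-c]furan-1-one | COc1cc([C@H]2OC(=O)[C@H]3[C@@H]2CO[C@@H]3c2ccc(O)c(O)c2)ccc1O | target

## Step count and risks

Total step count: 7. Longest linear sequence: 7 steps (1 to 13).

Most likely to fail, first: step 4. The electron-rich, doubly activated allylic ester may ionise or be over-oxidised in AcOH before the radical cyclises, or the ring expansion may stall at the cyclopropane. The fallback sets out from 8 and replaces the radical by a carbene. Diazo transfer (4-acetamidobenzenesulfonyl azide, Et3N, MeCN) should give (1S)-1-[4-(benzyloxy)-3-methoxyphenyl]prop-2-en-1-yl 3-[3,4-bis(benzyloxy)phenyl]-2-diazo-3-oxopropanoate F1. Rh2(OAc)4 (1 mol %) in CH2Cl2 at 40 °C should then effect the intramolecular cyclopropanation to 9, which is isolated. Heating 9 with NaI in acetone (or DABCO in DMSO) brings about the Cloke–Wilson ring expansion, and the fallback comes back to the route at 10.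

Second: step 6. Hydride transfer may show poor facial selectivity (attack syn to bromine), or the β-bromo oxocarbenium ion may lose Br+ and revert to 10. The fallback sets out from 10 and uses thermodynamic instead of kinetic control. Hydrogenation (H2, 3 atm, Pd/C, EtOAc/MeOH) should add hydrogen cis from the convex face and cleave the benzyl ethers to give the C6 epimer (3S,3aR,6R,6aS)-6-(3,4-dihydroxyphenyl)-3-(4-hydroxy-3-methoxyphenyl)tetrahydro-1H,3H-furo[3,4-c]furan-1-one F2. Catalytic HCl in EtOH then equilibrates the benzylic ether centre C6 through the ring-opened benzylic cation, the known acid epimerisation of furofuran lignans. The equilibrium position is not known for this lactone, so the exo isomer is separated by chromatography and F2 is resubmitted; the fallback comes back at 13.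

Third: step 3. The acid-labile allylic alcohol 4 may ionise, undergo allylic transposition or racemise on heating with the acidic acyl Meldrum's acid. The fallback sets out from 4 and 5 and forms the β-keto ester under cold basic conditions. Acetylation of 4 (Ac2O, pyridine, cat. DMAP, 0 °C) should give (1S)-1-[4-(benzyloxy)-3-methoxyphenyl]prop-2-en-1-yl acetate F3, and acid 5 with carbonyldiimidazole in THF should give [3,4-bis(benzyloxy)phenyl](1H-imidazol-1-yl)methanone F4. The enolate of F3 (LiN(SiMe3)2, 2.1 equiv, THF, −78 °C) is acylated by F4 in a crossed Claisen condensation and quenched cold with aq. NH4Cl; the fallback comes back at 8.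

Further compounds
F1 | step 4 | (1S)-1-[4-(benzyloxy)-3-methoxyphenyl]prop-2-en-1-yl 3-[3,4-bis(benzyloxy)phenyl]-2-diazo-3-oxopropanoate | COc1cc([C@@H](OC(=O)C(=[N+]=[N-])C(=O)c2ccc(OCc3ccccc3)c(OCc3ccccc3)c2)C=C)ccc1OCc1ccccc1
F2 | step 6 | (3S,3aR,6R,6aS)-6-(3,4-dihydroxyphenyl)-3-(4-hydroxy-3-methoxyphenyl)tetrahydro-1H,3H-furo[3,4-c]furan-1-one | COc1cc([C@H]2OC(=O)[C@H]3[C@@H]2CO[C@H]3c2ccc(O)c(O)c2)ccc1O
F3 | step 3 | (1S)-1-[4-(benzyloxy)-3-methoxyphenyl]prop-2-en-1-yl acetate | COc1cc([C@@H](OC(C)=O)C=C)ccc1OCc1ccccc1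
F4 | step 3 | [3,4-bis(benzyloxy)phenyl](1H-imidazol-1-yl)methanone | O=C(c1ccc(OCc2ccccc2)c(OCc2ccccc2)c1)n1ccnc1
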